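Catalyst wears out. In the flask, free catalyst takes up starting material and partner turns that into target, while second substrate may take catalyst and partner as well; the question is how far target gets before the catalyst is lost.

| flask | starting material | second substrate | partner | free catalyst | remark | time |
|---|---|---|---|---|---|---|
| winter | 5 mM | 5 mM | 7.5 mM | 5 µM | run made earlier |  |
| summer | 5 mM | 5 mM | 7.5 mM | 7.5 µM | run made earlier |  |
| dawn | 5 mM | 2.5 mM | 7.5 mM | 10 µM | run made earlier |  |
| flask | 5.0 mM | 5.00 mM | 7.50 mM | 10 µM |  | 5.0 min |

- winter (time / min: target / %, starting material / %): 0.250: 10.9, 89.3; 0.417: 17.9, 82.0; 0.833: 32.2, 67.8; 1.50: 47.3, 52.5; 3.00: 62.5, 37.4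
- summer (time / min: target / %, starting material / %): 0.250: 15.8, 83.9; 0.417: 24.8, 75.2; 0.833: 42.2, 57.5; 1.50: 58.0, 41.8; 3.00: 71.0, 28.9
- dawn (time / min: target / %, starting material / %): 0.667: 46.8, 52.9; 1.33: 66.6, 33.5; 2.00: 75.3, 24.9; 2.50: 79.2, 21.1; 3.00: 81.0, 18.9

(readings scatter by 0.3 percentage points)

- in percentages every species weighs as the starting material in it: one spent catalyst counts as two
- what was read earlier has a scatter of 0.3 percentage points, one standard deviation
- steps thought possible: starting material + free catalyst <-> catalyst intermediate A; partner + catalyst intermediate B -> free catalyst + second product; partner + catalyst intermediate A -> free catalyst + target; catalyst intermediate A + target -> spent catalyst; second substrate + free catalyst <-> catalyst intermediate B; 2 second substrate -> homo dimer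

- concentration of target at 5.0 min, in mM
- concentration of starting material at 5.0 min, in mM
- concentration of partner at 5.0 min, in mM

Two extreme versions of the flask can be solved in the head. In the first, catalyst and partner are both held at their charges, which the real flask does not do: the first winter reading gives an early first-order constant of 0.453 /min, which taken in proportion to catalyst becomes 0.905 /min at the flask's catalyst, a clock of 1.10 min, and this idealised reckoning gives 0.0541 mM of starting material at 5.0 min. In the second, wear goes with target made and not with time, so target levels off at a ceiling, estimated as the last reading plus later equal time steps whose gains are taken to shrink by one ratio. The dawn run, with the flask's catalyst but half its second substrate, gained 3.9 percentage points and then 1.8 points, a ratio of 0.462, so the ceiling reads 4.13 mM, roughly, given the scatter of 0.3 points. Because the clock is shorter than the time, the flask should stand near the ceiling, with 0.873 mM of starting material and 3.37 mM of partner, less whatever second substrate took, which no reading shows.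

The forecast says 4.16 mM, 0.83 mM and 3.1 mM, holding that “catalyst lost depends on target formed, not on time or charge”; its target stands above this ceiling.

The flask gives 3.99 mM of target, 0.990 mM of starting material and 1.25 mM of partner, with 2.25 mM of second product beside them.

    starting material + free catalyst ⇌ catalyst intermediate A (K = 230 /M, k = 4000 /M/s)
    partner + catalyst intermediate B → free catalyst + second product (k = 4600 /M/s)
    partner + catalyst intermediate A → free catalyst + target (k = 5700 /M/s)
    catalyst intermediate A + target → spent catalyst (k = 16.0 /M/s)
    second substrate + free catalyst ⇌ catalyst intermediate B (K = 1300 /M, k = 5400 /M/s)
    2 second substrate → homo dimer (k = 7.90 /M/s)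

The forward half-life of starting material on its step to catalyst intermediate A is 0.29 min, short against 5.0 min, yet at that time the flask holds 19.8% of its starting material with 91.9% of the catalyst spent. Ten times as long brings target to 4.08 mM, near the ceiling. The same flask charged with 20 mM of starting material has the same catalyst, so the ceiling says 4.13 mM of target and 15.9 mM of starting material; it gives 4.70 mM and 15.3 mM.

(The numbers in the tables are simulated with made-up constants, and the scatter is random.)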